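## Structural features

The target is a diaryl ether: ring A (C1–C6) and ring B (C1'–C6') are joined by a single oxygen between C6 and C1'. Each ring carries a hydroxyl ortho to that oxygen (C1–OH, C6'–OH) and two bromines meta to each other (C3/C5 and C3'/C5'). There is no stereocentre, so the whole problem is one of substitution pattern. The rings are not equivalent. In ring B the bromines lie ortho and para to the hydroxyl, the pattern phenol bromination gives. In ring A they lie ortho and para to the ether oxygen and meta to the hydroxyl, which bromination of the free phenol cannot deliver. The fragile groups are the four aryl C–Br bonds (halogen–metal exchange, oxidative addition to low-valent metals, hydrogenolysis) and the two electron-rich phenols. The real difficulty is the crowded C6–O–C1' linkage, flanked by C5–Br and C1–OH on ring A and by C6'–OH on ring B, combined with the meta-to-hydroxyl bromines of ring A. The key step uses the run C2(H)–C3(Br)–C4(H)–C5(Br) of ring A, which is the C6–C5–C4–C3 diene of 3,5-dibromo-2-pyrone. The remaining adjacent pair C6 (ether) and C1 (hydroxyl) is a two-carbon unit with a heteroatom at each end, which an alkyne bearing aryloxy and boron can supply.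

## Logic of the disconnections

18 ⇒ 17. The ring B hydroxyl at C6' is masked as its methyl ether (O–CH3 bond). That phenol must pass through peracid, divalent copper, bromine, a lithium amide and heat, and a methyl ether survives all of them. The gain is one robust mask for the whole route. The demand is a final dealkylation that spares four C–Br bonds and the diaryl ether.

17 ⇒ 16. The C1–O bond of ring A is exchanged for a C1–B bond. A boronate tolerates and electronically supports the ring-forming step, while a free or protected oxygen on the alkyne would give a doubly donor-substituted, unmanageable dienophile. The demand is a C–B oxidation that proceeds with retention at C1 and leaves C–Br alone.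

16 ⇒ 14 + 12 (through 15). The C1–C2 and C5–C6 bonds of ring A are cut and CO2 is re-inserted across C2/C5. Ring A falls apart into a four-carbon diene that already carries both bromines and a two-carbon alkyne that already carries the C6–O–C1' ether and the boron. The hindered diaryl ether therefore never has to be made by a coupling on a tetrabromide. The demand is regiochemistry: the boron-bearing carbon must bond to the diene terminus C6 of 14 and the aryloxy carbon to the bromine-bearing C3.

12 ⇒ 8 + 9 (through 10 and 11). The C(sp)–B bond is cut to an acetylide and a borate ester, and the triple bond is traced back to a bromoalkene by formal addition of HBr. The cut is made here so that the acetylide arises by amide-base elimination. No alkyllithium is used, since it would exchange with the two aryl bromides. The demand is that elimination and acetylene deprotonation outrun metalation of the arene.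

8 ⇒ 6 (through 7). The vinylic C–Br bond is removed, leaving a plain aryl vinyl ether. Bromine addition and dehydrobromination restore it in the forward sense. The demand is that bromine reacts at the enol ether double bond and not on the ring.

6 ⇒ 4 + 5. The O–C(sp2) bond of the vinyl ether is cut to a phenol and a vinylboron reagent. An oxidative copper coupling at room temperature involves no low-valent metal that could insert into C–Br.

4 ⇒ 2 (through 3) ⇒ 1. The C1'–O bond of ring B is traced to a C1'–CHO bond (aryl migration to oxygen in the forward sense), and the O–CH3 bond at C6' is traced to the free phenol. The meta-to-oxygen bromines of this ring, awkward to introduce by substitution, are thus bought in 1. The demand is aryl and not hydride migration in the peracid step.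

14 ⇒ 13. The two C–Br bonds of the pyrone are cut, one of them back to the carboxyl carbon. A single bromination/bromodecarboxylation delivers the diene.

## Other disconnections considered

Alternative 1: The cut goes through the four C–Br bonds (C3, C5, C3', C5') of 3,5-dibromo-2-(3,5-dibromo-2-hydroxyphenoxy)benzaldehyde A1, back to bromine-free 2-(2-hydroxyphenoxy)benzaldehyde A2. The formyl carbon stands where the C1 hydroxyl will appear after a closing Dakin-type oxidation to 18.
- Forward step: A2 would be brominated with Br2 in acetic acid on ring B (ortho and para to its hydroxyl) and then with FeBr3 on ring A. There the ether oxygen (ortho/para) and the formyl group (meta) point at the same carbons, C5 and C3.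
- In its favour: no protecting group, cheap reagents, concordant directing effects, and roughly four steps in all.
- Against it here: ring A is deactivated by the formyl group, so its two brominations need a Lewis acid while ring B still offers C4' and C2' (para and ortho to the ether oxygen). Over-bromination of ring B and incomplete bromination of ring A are both conceivable, and congeners differing by one bromine would be hard to separate. The aldehyde may also be oxidised by bromine in a protic medium, and the final aryl migration must work on a ring carrying two bromines.
- Comparison: both plans hide the C1 hydroxyl behind another element (carbon there, boron here). In predictability of the reaction type (electrophilic substitution against a cycloaddition with an untried dienophile) alternative 1 is at least the equal. In step economy it is clearly the better. The chosen plan is better only in that every bromine position is fixed by construction, so no isomer or congener question arises.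

Alternative 2: The cut removes both C–O bonds of ring B (C1'–O ether and C6'–O hydroxyl). Ring B becomes 3,5-dibromobenzyne A4 and ring A becomes 2,4-dibromo-6-methoxyphenol A6.
- Forward step: A4 would be released from an ortho-iodoaryl sulfonate such as 2,4-dibromo-6-iodophenyl 4-chlorobenzenesulfonate A5 by iodine–magnesium exchange with i-PrMgCl. The magnesium salt of A6 would add at the aryne carbon remote from bromine. The aryl anion left at C6', next to C5'–Br, would be trapped with B(OMe)3 and oxidised with H2O2 to 2,4-dibromo-6-(2,4-dibromo-6-methoxyphenoxy)phenol A3. Demethylation then gives 18.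
- In its favour: strongly convergent. A6 has its bromines ortho and para to its own hydroxyl and is therefore accessible by plain phenol bromination. The regiochemistry follows the well-established inductive control of a halogen at C3 of an aryne.
- Against it here: a magnesium phenoxide flanked by Br and OMe is a weak, hindered nucleophile for an aryne. The isopropyl Grignard reagent and its by-products can compete for A4. The aryl magnesium intermediate bears an ortho bromine and can itself collapse to a second aryne. The exchange must also discriminate iodine from four bromines.
- Comparison: both plans convert boron into the second hydroxyl and both rest on a polarisation argument for regiochemistry, so on these points the two are equal. In step economy and convergence alternative 2 is the better, at about five steps. The chosen plan has the advantage that its key intermediate is a neutral, storable aryl boronate formed without any organometallic base in the presence of C–Br bonds.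

Alternative 3: The cut is through C1'–C2' and C5'–C6' of ring B, giving 14 and 1,5-dibromo-2-[(2,2-dimethoxyethenyl)oxy]-3-methoxybenzene A8, the aryloxyketene dimethyl acetal built on A6.
- Forward step: [4+2] cycloaddition of A8 to 14, then loss of CO2 and of methanol, would give 1,5-dibromo-2-(3,5-dibromo-2-methoxyphenoxy)-3-methoxybenzene A7. A double demethylation then gives 18.
- In its favour: a ketene acetal is a much stronger donor dienophile than an alkyne and should react with 14 at lower temperature. Its polarisation (nucleophilic aryloxy-bearing carbon to C6 of 14, acetal carbon to C3) is unambiguous. No boron and no oxidation step are needed. Ring A again comes from the easily brominated A6.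
- Against it here: A8 must be made from an aryloxyacetic ester or ortho ester, where O- against C-functionalisation and β-loss of aryloxide are problems. A8 is hydrolytically labile, and its nucleophilic carbon is the more hindered one.
- Comparison: the ring-forming logic is the same pericyclic cascade on the same pyrone, so on mechanism the two are equal. Alternative 3 is the better in the steps after the key step (one against two), in the accessibility of its phenol and probably in reaction temperature. The chosen plan has no clear structural advantage for this target beyond differentiated oxygens in the product. Its dienophile 12 is likewise delicate, and is reached by elimination and borylation steps of known type.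

Key step: step 7

Remark on the chemistry: the atom maps of 12, 14 and 16 were checked against the target and need no correction. What is redesigned is the access to 12. A dichlorovinyl ether/alkyllithium sequence would expose two aryl C–Br bonds to halogen–lithium exchange, so the alkyne is instead generated from a bromovinyl ether with a lithium amide.

## Route

Step 1
Reactants: 1 3,5-dibromo-2-hydroxybenzaldehyde (3,5-dibromosalicylaldehyde)
Product: 2 3,5-dibromo-2-methoxybenzaldehyde
Conditions: MeI, K2CO3, DMF, rt → 40 °C
Reagents that add atoms: iodomethane, CI
Why: Williamson O-methylation of an acidic phenoxide; the small electrophile in a dipolar aprotic solvent copes with the flanking formyl and bromine groups.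

Step 2
Reactants: 2 3,5-dibromo-2-methoxybenzaldehyde
Product: 4 3,5-dibromo-2-methoxyphenol, via 3,5-dibromo-2-methoxyphenyl formate 3 (not isolated)
Conditions: mCPBA, CH2Cl2, 40 °C; NaHCO3 wash; then K2CO3 (0.1 equiv), MeOH, rt
Reagents that add atoms: 3-chloroperoxybenzoic acid (mCPBA), OOC(=O)c1cccc(Cl)c1
Why: Baeyer–Villiger (Dakin-type) oxidation in which the ortho-methoxy group favours aryl over hydride migration in the Criegee intermediate; the aryl formate is then cleaved by base-catalysed methanolysis.

Step 3
Reactants: 4 3,5-dibromo-2-methoxyphenol; 5 2,4,6-trivinylcyclotriboroxane–pyridine complex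
Product: 6 1,5-dibromo-3-(ethenyloxy)-2-methoxybenzene
Conditions: Cu(OAc)2 (1 equiv), pyridine, 4 Å MS, CH2Cl2, rt, air
Reagents that add atoms: none
Why: Chan–Lam oxidative O-vinylation of a phenol with a vinylboron reagent under divalent copper; at room temperature and without a low-valent metal the aryl bromides should be left alone.

Step 4
Reactants: 6 1,5-dibromo-3-(ethenyloxy)-2-methoxybenzene
Product: 8 1,5-dibromo-3-{[(Z)-2-bromoethenyl]oxy}-2-methoxybenzene, via 1,5-dibromo-3-(1,2-dibromoethoxy)-2-methoxybenzene 7 (not isolated)
Conditions: Br2, CH2Cl2, −78 °C; then i-Pr2NEt, −78 °C → 40 °C
Reagents that add atoms: bromine, BrBr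
Why: Electrophilic addition of bromine to the enol ether double bond (far faster than substitution on the twice-brominated ring), then dehydrobromination of the α-bromo ether by a hindered amine, which for β-halovinyl ethers is expected to favour the Z isomer.

Step 5
Reactants: 8 1,5-dibromo-3-{[(Z)-2-bromoethenyl]oxy}-2-methoxybenzene; 9 2-isopropoxy-4,4,5,5-tetramethyl-1,3,2-dioxaborolane
Product: 12 2-[(3,5-dibromo-2-methoxyphenoxy)ethynyl]-4,4,5,5-tetramethyl-1,3,2-dioxaborolane, via lithium (3,5-dibromo-2-methoxyphenoxy)ethynide 10 (not isolated), via lithium alkynyl(isopropoxy)borate 11 (not isolated)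
Conditions: LiN(i-Pr)2 (LDA, 2.05 equiv, added slowly to 8), THF, −78 °C; 9, −78 °C; then HCl·Et2O (1.05 equiv), −78 °C → rt
Reagents that add atoms: none
Why: Anti-periplanar E2 loss of HBr from the Z bromovinyl ether gives the aryloxyacetylene, whose acidic sp C–H takes the second equivalent of amide at once, so the base stays limiting and no halogen–lithium exchange reagent is ever present. The acetylide then adds to the boron of 9 and anhydrous HCl expels isopropanol from the borate, the standard route to alkynyl pinacol boronates.

Step 6
Reactants: 13 coumalic acid (2-oxo-2H-pyran-5-carboxylic acid)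
Product: 14 3,5-dibromo-2H-pyran-2-one
Conditions: NBS (2.2 equiv), LiOAc (0.2 equiv), MeCN–H2O, rt
Reagents that add atoms: N-bromosuccinimide, O=C1CCC(=O)N1Br
Why: Bromodecarboxylation at C5 (ipso attack at the carboxylate-bearing carbon with loss of CO2) combined with electrophilic bromination at the nucleophilic C3 of the pyrone.

Step 7
Reactants: 14 3,5-dibromo-2H-pyran-2-one; 12 2-[(3,5-dibromo-2-methoxyphenoxy)ethynyl]-4,4,5,5-tetramethyl-1,3,2-dioxaborolane
Product: 16 2-[3,5-dibromo-2-(3,5-dibromo-2-methoxyphenoxy)phenyl]-4,4,5,5-tetramethyl-1,3,2-dioxaborolane, via bicyclic lactone cycloadduct 15 (not isolated)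
Conditions: toluene, 120 °C, sealed tube, Ar
Reagents that add atoms: none
Why: The diene C3=C4–C5=C6 of 14 and the triple bond of 12 combine in an asynchronous Diels–Alder reaction to the 2-oxabicyclo[2.2.2]octadienone 15, which loses CO2 by retro-[4+2] and is aromatic at once. The closest known reaction type is the cycloaddition–decarboxylation of 2-pyrones with alkynyl boronates to aryl boronates. Ring A is closed by this intermolecular [4+2] event, which forms C1–C2 and C5–C6 together; the CO2 extrusion only unveils the benzene ring. The two bridgehead stereocentres of racemic 15 are destroyed on aromatisation, so no stereochemical control is needed. The selectivity required is regiochemical, and it is secured by matched polarisation. The aryloxy lone pair makes the boron-bearing carbon nucleophilic and the empty boron orbital makes the aryloxy-bearing carbon electrophilic, while in 14 C6 is the electrophilic and C3 the nucleophilic diene terminus. The boron-bearing carbon should therefore bond to C6 and the aryloxy carbon to C3, the same sense in which 14 is known to take up donor-substituted alkenes. Boron thus ends at C1 beside C2–H and the ether at C6 beside C5–Br. The step is purely thermal and reagent-free, so the C–Br bonds, the ether and the C–B bond are not put at risk, and the donor alkyne paired with an electron-poor pyrone should allow a lower temperature than simple alkynyl boronates need.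

Step 8
Reactants: 16 2-[3,5-dibromo-2-(3,5-dibromo-2-methoxyphenoxy)phenyl]-4,4,5,5-tetramethyl-1,3,2-dioxaborolane
Product: 17 3,5-dibromo-2-(3,5-dibromo-2-methoxyphenoxy)phenol
Conditions: 30% H2O2, 1 M NaOH, THF, 0 °C → rt; then 1 M HCl
Reagents that add atoms: hydrogen peroxide, OO
Why: Hydroperoxide adds to boron and the aryl group migrates from boron to oxygen with retention at C1 (standard boronate oxidation); hydrolysis of the borate frees the phenol, and aryl bromides are inert to these conditions.

Step 9
Reactants: 17 3,5-dibromo-2-(3,5-dibromo-2-methoxyphenoxy)phenol
Product: 18 3,5-dibromo-2-(3,5-dibromo-2-hydroxyphenoxy)phenol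
Conditions: BBr3 (3 equiv), CH2Cl2, −78 °C → rt; then H2O
Reagents that add atoms: none
Why: Lewis acid-mediated demethylation: boron coordinates the methoxy oxygen and bromide attacks the methyl carbon. The diaryl ether offers no sp3 carbon for this SN2 step, and the C–Br bonds are inert to BBr3.

## Compound list

1 | 3,5-dibromo-2-hydroxybenzaldehyde (3,5-dibromosalicylaldehyde) | O=Cc1cc(Br)cc(Br)c1O | starting material
2 | 3,5-dibromo-2-methoxybenzaldehyde | COc1c(Br)cc(Br)cc1C=O | intermediate
3 | 3,5-dibromo-2-methoxyphenyl formate | COc1c(Br)cc(Br)cc1OC=O | intermediate (not isolated)
4 | 3,5-dibromo-2-methoxyphenol | COc1c(O)cc(Br)cc1Br | intermediate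
5 | 2,4,6-trivinylcyclotriboroxane–pyridine complex | C=CB1OB(C=C)OB(C=C)O1.c1ccncc1 | starting material
6 | 1,5-dibromo-3-(ethenyloxy)-2-methoxybenzene | COc1c(Br)cc(Br)cc1OC=C | intermediate
7 | 1,5-dibromo-3-(1,2-dibromoethoxy)-2-methoxybenzene (racemic) | COc1c(Br)cc(Br)cc1OC(Br)CBr | intermediate (not isolated)
8 | 1,5-dibromo-3-{[(Z)-2-bromoethenyl]oxy}-2-methoxybenzene | COc1c(Br)cc(Br)cc1O/C=C\Br | intermediate
9 | 2-isopropoxy-4,4,5,5-tetramethyl-1,3,2-dioxaborolane | CC(C)OB1OC(C)(C)C(C)(C)O1 | starting material
10 | lithium (3,5-dibromo-2-methoxyphenoxy)ethynide | [Li+].[C-]#COc1cc(Br)cc(Br)c1OC | intermediate (not isolated)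
11 | lithium [(3,5-dibromo-2-methoxyphenoxy)ethynyl](isopropoxy)(pinacolato)borate | [Li+].CC(C)O[B-]1(OC(C)(C)C(C)(C)O1)C#COc1cc(Br)cc(Br)c1OC | intermediate (not isolated)
12 | 2-[(3,5-dibromo-2-methoxyphenoxy)ethynyl]-4,4,5,5-tetramethyl-1,3,2-dioxaborolane | CC1(C)OB(OC1(C)C)C#COc1cc(Br)cc(Br)c1OC | intermediate
13 | coumalic acid (2-oxo-2H-pyran-5-carboxylic acid) | O=C(O)C1=COC(=O)C=C1 | starting material
14 | 3,5-dibromo-2H-pyran-2-one | O=C1OC=C(Br)C=C1Br | intermediate
15 | 4,7-dibromo-5-(3,5-dibromo-2-methoxyphenoxy)-6-(4,4,5,5-tetramethyl-1,3,2-dioxaborolan-2-yl)-2-oxabicyclo[2.2.2]octa-5,7-dien-3-one (racemic; bridgehead configuration fixed by the bicycle) | O=C1OC2C(Br)=CC1(Br)C(Oc1cc(Br)cc(Br)c1OC)=C2B1OC(C)(C)C(C)(C)O1 | intermediate (not isolated)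
16 | 2-[3,5-dibromo-2-(3,5-dibromo-2-methoxyphenoxy)phenyl]-4,4,5,5-tetramethyl-1,3,2-dioxaborolane | CC1(C)OB(OC1(C)C)c1cc(Br)cc(Br)c1Oc1cc(Br)cc(Br)c1OC | intermediate
17 | 3,5-dibromo-2-(3,5-dibromo-2-methoxyphenoxy)phenol | COc1c(Br)cc(Br)cc1Oc1c(O)cc(Br)cc1Br | intermediate
18 | 3,5-dibromo-2-(3,5-dibromo-2-hydroxyphenoxy)phenol | Oc1cc(Br)cc(Br)c1Oc1cc(Br)cc(Br)c1O | target

## Step count and risks

Total step count: 9. Longest linear sequence: 8 steps (steps 1–5, then 7–9); step 6 is a one-step side branch.

Least certain steps:

Step 7 (key step). The most likely failures are erosion of regiocontrol (the aryloxy carbon bonding to C6 of the pyrone instead of C3, which would place boron beside bromine) and thermal oligomerisation or protodeboronation of the ynol ether boronate before it is consumed. The dienophile is untried in this reaction and both its ends are substituted. Fallback, known chemistry only: the cycloaddition is abandoned and the ether is made by nucleophilic aromatic substitution. Setting out from 4, its potassium salt (K2CO3, DMF, 100 °C) displaces fluoride from purchasable 3,5-dibromo-2-fluorobenzaldehyde F1, whose formyl group activates the ortho C–F bond, to give 3,5-dibromo-2-(3,5-dibromo-2-methoxyphenoxy)benzaldehyde F2. Baeyer–Villiger oxidation with mCPBA to 3,5-dibromo-2-(3,5-dibromo-2-methoxyphenoxy)phenyl formate F3 and methanolysis come back to the route at 17.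

Step 5. What may go wrong is metalation of the arene at the C–H flanked by two bromines when amide is locally in excess (followed by aryne formation), β-loss of aryloxide after deprotonation at the bromine-bearing vinyl carbon, and addition of HCl across the acid-sensitive ynol ether during the quench. Fallback: setting out from 8, the elimination is separated from the metalation. KOt-Bu in THF (−40 → 0 °C) effects the dehydrobromination, classical for aryloxyacetylenes with alkoxide or hydroxide bases, to 1,5-dibromo-3-(ethynyloxy)-2-methoxybenzene F4, which is kept as a cold solution. One equivalent of LiN(SiMe3)2, too weak a base to touch the arene, then deprotonates the alkyne and comes back to the route at 10.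

Step 2. Hydride migration may compete with aryl migration in the Criegee intermediate, because the methoxy group is twisted out of conjugation by its two ortho neighbours and the ring carries two bromines; this would give the benzoic acid. Fallback: setting out from 1, the free salicylaldehyde undergoes the Dakin oxidation (H2O2, aqueous NaOH), in which the ortho-phenoxide enforces aryl migration, through 3,5-dibromo-2-hydroxyphenyl formate F5 to 3,5-dibromobenzene-1,2-diol F6. Mono-methylation with MeI and one equivalent of Li2CO3 in DMF at the more acidic hydroxyl (the one ortho and para to bromine) comes back to the route at 4.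

Step 3. Slow copper–oxygen bond formation with a weakly nucleophilic, ortho-substituted phenol may let oxidative self-coupling of the phenol take over. Fallback: setting out from 4, O-alkylation with excess 1,2-dibromoethane (K2CO3, MeCN, reflux) gives 1,5-dibromo-3-(2-bromoethoxy)-2-methoxybenzene F7, and E2 elimination with KOt-Bu in THF comes back to the route at 6.

## Further compounds

F1 | step 7 | 3,5-dibromo-2-fluorobenzaldehyde | O=Cc1cc(Br)cc(Br)c1F
F2 | step 7 | 3,5-dibromo-2-(3,5-dibromo-2-methoxyphenoxy)benzaldehyde | COc1c(Br)cc(Br)cc1Oc1c(C=O)cc(Br)cc1Br
F3 | step 7 | 3,5-dibromo-2-(3,5-dibromo-2-methoxyphenoxy)phenyl formate | COc1c(Br)cc(Br)cc1Oc1c(OC=O)cc(Br)cc1Br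
F4 | step 5 | 1,5-dibromo-3-(ethynyloxy)-2-methoxybenzene | C#COc1cc(Br)cc(Br)c1OC
F5 | step 2 | 3,5-dibromo-2-hydroxyphenyl formate | O=COc1cc(Br)cc(Br)c1O
F6 | step 2 | 3,5-dibromobenzene-1,2-diol | Oc1cc(Br)cc(Br)c1O
F7 | step 3 | 1,5-dibromo-3-(2-bromoethoxy)-2-methoxybenzene | COc1c(Br)cc(Br)cc1OCCBr
A1 | alternative 1 | 3,5-dibromo-2-(3,5-dibromo-2-hydroxyphenoxy)benzaldehyde | O=Cc1cc(Br)cc(Br)c1Oc1cc(Br)cc(Br)c1O
A2 | alternative 1 | 2-(2-hydroxyphenoxy)benzaldehyde | O=Cc1ccccc1Oc1ccccc1O
A3 | alternative 2 | 2,4-dibromo-6-(2,4-dibromo-6-methoxyphenoxy)phenol | COc1cc(Br)cc(Br)c1Oc1cc(Br)cc(Br)c1O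
A4 | alternative 2 | 3,5-dibromobenzyne (3,5-dibromo-1,2-didehydrobenzene) | BrC1=CC(Br)=CC#C1
A5 | alternative 2 | 2,4-dibromo-6-iodophenyl 4-chlorobenzenesulfonate | O=S(=O)(Oc1c(Br)cc(Br)cc1I)c1ccc(Cl)cc1
A6 | alternative 2 | 2,4-dibromo-6-methoxyphenol | COc1cc(Br)cc(Br)c1O
A7 | alternative 3 | 1,5-dibromo-2-(3,5-dibromo-2-methoxyphenoxy)-3-methoxybenzene | COc1cc(Br)cc(Br)c1Oc1cc(Br)cc(Br)c1OC
A8 | alternative 3 | 1,5-dibromo-2-[(2,2-dimethoxyethenyl)oxy]-3-methoxybenzene | COC(OC)=COc1c(Br)cc(Br)cc1OC
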